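**Retrosynthetic overview**
Germacrane numbering is used throughout: ring C1–C10; C11, C12, C13 are the lactone α-carbon, carbonyl and exo-methylene; C14 sits on C10 and C15 on C4. The C8 ester, C14 acetate and C15 aldehyde are adjusted after the skeleton is complete.
Key disconnection: the α-methylene-γ-lactone ring is removed in one retro-(3+2) step (bonds O–C6 and C7–C11), leaving a ten-membered carbocyclic 4,6-diene and 2-bromoacrylic acid.
Enabling feature: in the five-membered lactone ring the oxygen sits on C6, which is allylic to the ring alkene C4=C5, and C7 carries the sp2 carbon C11. This O–C6–C5=C4 / C7–C11(=C13) array is what carbopalladation of a C4=C5–C6=C7 ring diene, followed by carboxylate capture of the C4–C6 allyl unit, leaves behind.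
The ten-membered ring comes from ring-closing metathesis at C6=C7. C1=C10 comes from a Horner–Wadsworth–Emmons reaction of a phosphono-butyrolactone (temporary ring O8–C14, C8 from (R)-2-vinyloxirane), and C4=C5 from a Horner–Wadsworth–Emmons reaction with acrolein.
Ring order: temporary butyrolactone (opened by reduction), then the ten-membered carbocycle, then the γ-lactone as the last ring.

Key step: step 11

Remark (assumption): the E descriptors at C1=C10 and C4=C5 are read as ring-cis double bonds (C9/C2 cis and C3/C6 cis), the lactone as trans-fused (H6/H7 trans) with O8 trans to C11; (R)-2-vinyloxirane and 2-bromoacrylic acid are taken as purchasable.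

**Route**

Step 1
Reactants: 1 triethyl phosphonoacetate; 2 3-bromo-1,1-dimethoxypropane
Product: 3 ethyl 2-(diethoxyphosphoryl)-5,5-dimethoxypentanoate
Conditions: NaH, DMF, 0 °C; then 2, n-Bu4NI (cat.), 60 °C
Reagents that add atoms: none
Why: C-alkylation of the sodium phosphonoacetate carbanion with a primary bromide (phosphonate alkylation); the acetal is stable to base.

Step 2
Reactants: 3 ethyl 2-(diethoxyphosphoryl)-5,5-dimethoxypentanoate; 4 acrolein
Product: 5 ethyl (2E)-2-(3,3-dimethoxypropyl)penta-2,4-dienoate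
Conditions: NaH, THF, 0 °C; then 4, −78 → 0 °C
Reagents that add atoms: none
Why: Horner–Wadsworth–Emmons olefination of acrolein with the α-branched phosphonate should give mainly the (E)-dienoate (ester trans to the vinyl group), the geometry that becomes the ring-cis C4=C5 bond; the minor Z isomer would be removed by chromatography.

Step 3
Reactants: 5 ethyl (2E)-2-(3,3-dimethoxypropyl)penta-2,4-dienoate
Product: 6 (2E)-2-(3,3-dimethoxypropyl)penta-2,4-dien-1-ol
Conditions: i-Bu2AlH (2.2 equiv), CH2Cl2, −78 °C; aq. potassium sodium tartrate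
Reagents that add atoms: none
Why: 1,2-reduction of the dienoate to the allylic alcohol with i-Bu2AlH at low temperature leaves the diene geometry and the acetal untouched.

Step 4
Reactants: 6 (2E)-2-(3,3-dimethoxypropyl)penta-2,4-dien-1-ol
Product: 7 (2E)-2-(3,3-dimethoxypropyl)penta-2,4-dien-1-yl 4-methoxybenzyl ether
Conditions: NaH, PMBCl, n-Bu4NI (cat.), DMF, 0 °C → rt
Reagents that add atoms: 4-methoxybenzyl chloride, COc1ccc(CCl)cc1
Why: Williamson etherification gives a PMB ether that survives base, hydride, metathesis and palladium and can be removed oxidatively at the end.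

Step 5
Reactants: 7 (2E)-2-(3,3-dimethoxypropyl)penta-2,4-dien-1-yl 4-methoxybenzyl ether
Product: 8 (4E)-4-[(4-methoxybenzyloxy)methyl]hepta-4,6-dienal
Conditions: PPTS (cat.), acetone/H2O (9:1), 50 °C
Reagents that add atoms: water, O
Why: mild acid-catalysed acetal hydrolysis frees the C1 aldehyde without touching the PMB ether or the diene.

Step 6
Reactants: 9 (R)-2-vinyloxirane; 1 triethyl phosphonoacetate
Product: 11 diethyl [(5S)-2-oxo-5-vinyloxolan-3-yl]phosphonate (both C3 epimers), via sodium alkoxide 10 (not isolated)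
Conditions: NaH, THF, 0 °C; then 9, sealed tube, 65 °C; aq. NH4Cl
Reagents that add atoms: none
Why: epoxide opening–lactonisation: the soft phosphonoacetate carbanion attacks the unsubstituted epoxide carbon under basic conditions and alkoxide 10 closes onto the ester with loss of ethoxide; the C8 stereocentre is taken unchanged from 9 because its C–O bond is never broken.

Step 7
Reactants: 11 diethyl [(5S)-2-oxo-5-vinyloxolan-3-yl]phosphonate; 8 (4E)-4-[(4-methoxybenzyloxy)methyl]hepta-4,6-dienal
Product: 12 (3E,5S)-3-{(4E)-4-[(4-methoxybenzyloxy)methyl]hepta-4,6-dien-1-ylidene}-5-vinyloxolan-2-one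
Conditions: NaH, THF, 0 °C → rt
Reagents that add atoms: none
Why: Horner–Wadsworth–Emmons reaction of the α-phosphono lactone should give the (E)-alkylidene lactone (chain trans to the lactone carbonyl), which places C9 and C2 cis about C1=C10 as the target requires.

Step 8
Reactants: 12 (3E,5S)-3-{(4E)-4-[(4-methoxybenzyloxy)methyl]hepta-4,6-dien-1-ylidene}-5-vinyloxolan-2-one
Product: 13 (3S,5E,9E)-5-(hydroxymethyl)-9-[(4-methoxybenzyloxy)methyl]dodeca-1,5,9,11-tetraen-3-ol
Conditions: i-Bu2AlH (4 equiv), CH2Cl2, −78 → −20 °C; aq. potassium sodium tartrate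
Reagents that add atoms: none
Why: exhaustive 1,2-reduction of the unsaturated lactone with i-Bu2AlH opens the temporary ring to the C8/C14 diol without touching the alkenes or the PMB ether.

Step 9
Reactants: 13 (3S,5E,9E)-5-(hydroxymethyl)-9-[(4-methoxybenzyloxy)methyl]dodeca-1,5,9,11-tetraen-3-ol
Product: 14 (3S,5E,9E)-3-(tert-butyldimethylsilyloxy)-5-[(tert-butyldimethylsilyloxy)methyl]-9-[(4-methoxybenzyloxy)methyl]dodeca-1,5,9,11-tetraene
Conditions: TBSCl (2.5 equiv), imidazole, DMF, rt
Reagents that add atoms: tert-butyldimethylsilyl chloride, CC(C)(C)[Si](C)(C)Cl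
Why: silylation of both hydroxyls gives ethers that, unlike allylic esters, cannot ionise under zerovalent palladium, and makes the C8 substituent bulky for the later face selection.

Step 10
Reactants: 14 (3S,5E,9E)-3-(tert-butyldimethylsilyloxy)-5-[(tert-butyldimethylsilyloxy)methyl]-9-[(4-methoxybenzyloxy)methyl]dodeca-1,5,9,11-tetraene
Product: 15 (8S)-8,14-bis(tert-butyldimethylsilyloxy)-15-(4-methoxybenzyloxy)germacra-1(10),4,6-triene, 1(10)E,4E,6Z (all three ring double bonds ring-cis)
Conditions: second-generation Grubbs catalyst (H2IMes)(PCy3)Cl2Ru=CHPh (10 mol %), CH2Cl2 (0.001 M), 40 °C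
Reagents that add atoms: none
Why: ring-closing metathesis joins the two monosubstituted termini (the trisubstituted alkenes are unreactive) with loss of ethene; the two ring-cis trisubstituted alkenes already in the chain fold it, and the new C6=C7 bond should form Z, the less strained arrangement of a conjugated diene in a ten-membered ring.

Step 11
Reactants: 15 (8S)-8,14-bis(tert-butyldimethylsilyloxy)-15-(4-methoxybenzyloxy)germacra-1(10),4,6-triene; 16 2-bromoacrylic acid
Product: 19 (6R,7S,8S)-8,14-bis(tert-butyldimethylsilyloxy)-15-(4-methoxybenzyloxy)germacra-1(10),4,11(13)-trien-12,6-olide, via vinylpalladium bromide 17 (not isolated), via allylpalladium bromide 18 (not isolated)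
Conditions: Pd(OAc)2 (10 mol %), n-Bu4NCl (2 equiv), NaHCO3 (3 equiv), DMF, 80 °C; 16 (3 equiv) added over 6 h
Reagents that add atoms: none
Why: Larock-type palladium-catalysed (3+2) heteroannulation of a 1,3-diene with a 2-haloalkenoic acid: zerovalent palladium (formed from Pd(OAc)2) inserts into the C–Br bond of 16 to give vinylpalladium 17, which adds syn across C6=C7 with C11 going to C7 and palladium to C6, giving the C4–C6 allylpalladium 18 (drawn in its C6-bound form). The closest known reaction type is the palladium-catalysed annulation of 1,3-dienes by aryl and vinylic halides that carry an OH, NHR or CO2H group. The only ring closed is the five-membered lactone, formed in a 5-exo mode when the carboxylate oxygen attacks C6, the allyl terminus next to C7; this releases zerovalent palladium and leaves C4=C5 in place with the ring-cis geometry of the diene, because syn/anti exchange at C4 would need a tertiary carbon–palladium bond. C7 is set by substrate control, the vinylpalladium adding to the diene face anti to the bulky C8 silyloxy group (C11 trans to O8); C6 is set by the mechanism, because chloride keeps the carboxylate off the metal so that, after rotation about C6–C7, it attacks anti to palladium, and net anti addition across the (Z)-C6=C7 bond means a trans ring fusion (H6/H7 trans), which is also the fusion expected if the allylic lactone re-ionises and equilibrates. The step needs site selectivity (conjugated diene over the isolated trisubstituted C1=C10 alkene), regioselectivity (the CH terminus C7 over the fully substituted C4), face selectivity (C8 OTBS) and capture at C6 instead of C4 (five- against seven-membered ring); silyl and PMB ethers were chosen because they do not ionise under zerovalent palladium, and slow addition of 16 limits a second Heck reaction at the new exo-methylene lactone.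

Step 12
Reactants: 19 (6R,7S,8S)-8,14-bis(tert-butyldimethylsilyloxy)-15-(4-methoxybenzyloxy)germacra-1(10),4,11(13)-trien-12,6-olide
Product: 20 (6R,7R,8S)-8,14-dihydroxy-15-(4-methoxybenzyloxy)germacra-1(10),4,11(13)-trien-12,6-olide
Conditions: HF·pyridine, pyridine, THF, 0 °C → rt
Reagents that add atoms: none
Why: fluoride-mediated desilylation under buffered, slightly acidic conditions cleaves both silyl ethers while the lactone, its exo-methylene group and the PMB ether are stable, and avoids the base that could move the lactone to O8.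

Step 13
Reactants: 20 (6R,7R,8S)-8,14-dihydroxy-15-(4-methoxybenzyloxy)germacra-1(10),4,11(13)-trien-12,6-olide
Product: 21 (6R,7R,8S)-14-acetoxy-8-hydroxy-15-(4-methoxybenzyloxy)germacra-1(10),4,11(13)-trien-12,6-olide
Conditions: Ac2O (1.1 equiv), 2,4,6-collidine, CH2Cl2, −20 → 0 °C
Reagents that add atoms: acetic anhydride, CC(=O)OC(C)=O
Why: chemoselective acylation: the primary allylic C14 hydroxyl should react much faster than the hindered secondary C8 hydroxyl next to the ring fusion.

Step 14
Reactants: 22 ethyl 2-(hydroxymethyl)acrylate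
Product: 23 ethyl 2-[(tert-butyldimethylsilyloxy)methyl]acrylate
Conditions: TBSCl, imidazole, CH2Cl2, 0 °C → rt
Reagents that add atoms: tert-butyldimethylsilyl chloride, CC(C)(C)[Si](C)(C)Cl
Why: standard silylation of the primary allylic alcohol masks the side-chain hydroxyl for the esterification.

Step 15
Reactants: 23 ethyl 2-[(tert-butyldimethylsilyloxy)methyl]acrylate
Product: 24 2-[(tert-butyldimethylsilyloxy)methyl]acrylic acid
Conditions: LiOH·H2O, THF/H2O (3:1), 0 °C; then 1 M HCl to pH 4, 0 °C
Reagents that add atoms: lithium hydroxide, [Li+].[OH-]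
Why: saponification of the ethyl ester at 0 °C followed by careful acidification; the primary silyl ether tolerates both.

Step 16
Reactants: 21 (6R,7R,8S)-14-acetoxy-8-hydroxy-15-(4-methoxybenzyloxy)germacra-1(10),4,11(13)-trien-12,6-olide; 24 2-[(tert-butyldimethylsilyloxy)methyl]acrylic acid
Product: 25 (6R,7R,8S)-14-acetoxy-8-{2-[(tert-butyldimethylsilyloxy)methyl]acryloyloxy}-15-(4-methoxybenzyloxy)germacra-1(10),4,11(13)-trien-12,6-olide
Conditions: N,N'-diisopropylcarbodiimide, DMAP (cat.), CH2Cl2, 0 °C → rt
Reagents that add atoms: none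
Why: Steglich esterification acylates the C8 hydroxyl with retention at C8 under nearly neutral conditions that preserve the methylene lactone and the allylic acetate.

Step 17
Reactants: 25 (6R,7R,8S)-14-acetoxy-8-{2-[(tert-butyldimethylsilyloxy)methyl]acryloyloxy}-15-(4-methoxybenzyloxy)germacra-1(10),4,11(13)-trien-12,6-olide
Product: 26 (6R,7R,8S)-14-acetoxy-8-{2-[(tert-butyldimethylsilyloxy)methyl]acryloyloxy}-15-hydroxygermacra-1(10),4,11(13)-trien-12,6-olide
Conditions: DDQ (1.5 equiv), CH2Cl2/pH 7 buffer (10:1), 0 °C → rt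
Reagents that add atoms: none
Why: oxidative cleavage of the PMB ether by DDQ in wet CH2Cl2; silyl ether, esters and alkenes are inert to it.

Step 18
Reactants: 26 (6R,7R,8S)-14-acetoxy-8-{2-[(tert-butyldimethylsilyloxy)methyl]acryloyloxy}-15-hydroxygermacra-1(10),4,11(13)-trien-12,6-olide
Product: 27 (6R,7R,8S)-14-acetoxy-8-{2-[(tert-butyldimethylsilyloxy)methyl]acryloyloxy}-15-oxogermacra-1(10),4,11(13)-trien-12,6-olide
Conditions: MnO2 (20 equiv), CH2Cl2, rt
Reagents that add atoms: none
Why: MnO2 oxidises only the allylic C15 alcohol to the enal under neutral conditions that should leave the ring-cis C4=C5 geometry and the side-chain silyl ether untouched.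

Step 19
Reactants: 27 (6R,7R,8S)-14-acetoxy-8-{2-[(tert-butyldimethylsilyloxy)methyl]acryloyloxy}-15-oxogermacra-1(10),4,11(13)-trien-12,6-olide
Product: 28 (6R,7R,8S)-14-acetoxy-8-[2-(hydroxymethyl)acryloyloxy]-15-oxogermacra-1(10),4,11(13)-trien-12,6-olide (CNP0198933.2)
Conditions: HF·pyridine, pyridine, THF, 0 °C
Reagents that add atoms: none
Why: fluoride-mediated desilylation under buffered conditions frees the side-chain hydroxyl while avoiding strong base that could eliminate the γ-acyloxy enal.

**Compound list**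

1 | triethyl phosphonoacetate | CCOC(=O)CP(=O)(OCC)OCC | starting material
2 | 3-bromo-1,1-dimethoxypropane | COC(OC)CCBr | starting material
3 | ethyl 2-(diethoxyphosphoryl)-5,5-dimethoxypentanoate (racemic) | CCOC(=O)C(CCC(OC)OC)P(=O)(OCC)OCC | intermediate
4 | acrolein | C=CC=O | starting material
5 | ethyl (2E)-2-(3,3-dimethoxypropyl)penta-2,4-dienoate | C=C/C=C(/C(=O)OCC)CCC(OC)OC | intermediate
6 | (2E)-2-(3,3-dimethoxypropyl)penta-2,4-dien-1-ol | C=C/C=C(/CO)CCC(OC)OC | intermediate
7 | (2E)-2-(3,3-dimethoxypropyl)penta-2,4-dien-1-yl 4-methoxybenzyl ether | C=C/C=C(/COCc1ccc(OC)cc1)CCC(OC)OC | intermediate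
8 | (4E)-4-[(4-methoxybenzyloxy)methyl]hepta-4,6-dienal | C=C/C=C(/COCc1ccc(OC)cc1)CCC=O | intermediate
9 | (R)-2-vinyloxirane | C=C[C@@H]1CO1 | starting material
10 | sodium alkoxide of ethyl (4S)-2-(diethoxyphosphoryl)-4-hydroxyhex-5-enoate | C=C[C@@H]([O-])CC(C(=O)OCC)P(=O)(OCC)OCC.[Na+] | intermediate
11 | diethyl [(5S)-2-oxo-5-vinyloxolan-3-yl]phosphonate (both C3 epimers) | C=C[C@@H]1CC(P(=O)(OCC)OCC)C(=O)O1 | intermediate
12 | (3E,5S)-3-{(4E)-4-[(4-methoxybenzyloxy)methyl]hepta-4,6-dien-1-ylidene}-5-vinyloxolan-2-one | C=C[C@@H]1C/C(=C\CC/C(COCc2ccc(OC)cc2)=C\C=C)C(=O)O1 | intermediate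
13 | (3S,5E,9E)-5-(hydroxymethyl)-9-[(4-methoxybenzyloxy)methyl]dodeca-1,5,9,11-tetraen-3-ol | C=C[C@@H](O)C/C(CO)=C\CC/C(COCc1ccc(OC)cc1)=C\C=C | intermediate
14 | (3S,5E,9E)-3-(tert-butyldimethylsilyloxy)-5-[(tert-butyldimethylsilyloxy)methyl]-9-[(4-methoxybenzyloxy)methyl]dodeca-1,5,9,11-tetraene | C=C[C@@H](O[Si](C)(C)C(C)(C)C)C/C(CO[Si](C)(C)C(C)(C)C)=C\CC/C(COCc1ccc(OC)cc1)=C\C=C | intermediate
15 | (8S)-8,14-bis(tert-butyldimethylsilyloxy)-15-(4-methoxybenzyloxy)germacra-1(10),4,6-triene, 1(10)E,4E,6Z, all ring-cis | CC(C)(C)[Si](C)(C)O[C@H]1C/C(CO[Si](C)(C)C(C)(C)C)=C\CC/C(COCc2ccc(OC)cc2)=C\C=C/1 | intermediate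
16 | 2-bromoacrylic acid | C=C(Br)C(=O)O | starting material
17 | sodium 2-(bromopalladio)acrylate (vinylpalladium bromide, divalent palladium) | C=C([Pd]Br)C(=O)[O-].[Na+] | intermediate
18 | sodium 2-[(8S)-6-(bromopalladio)-8,14-bis(tert-butyldimethylsilyloxy)-15-(4-methoxybenzyloxy)germacra-1(10),4-dien-7-yl]acrylate, Pd on C6 cis to the C7–C11 bond (C6-bound form of the C4–C6 allylpalladium) | CC(C)(C)[Si](C)(C)O[C@H]1C/C(CO[Si](C)(C)C(C)(C)C)=C\CC/C(COCc2ccc(OC)cc2)=C\[C@H]([Pd]Br)[C@@H]1C(=C)C(=O)[O-].[Na+] | intermediate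
19 | (6R,7S,8S)-8,14-bis(tert-butyldimethylsilyloxy)-15-(4-methoxybenzyloxy)germacra-1(10),4,11(13)-trien-12,6-olide (trans-fused; the 7-descriptor is S only because silicon on O8 raises the rank of C8, the arrangement in space is that of the target) | CC(C)(C)[Si](C)(C)O[C@H]1C/C(CO[Si](C)(C)C(C)(C)C)=C\CC/C(COCc3ccc(OC)cc3)=C\[C@H]2OC(=O)C(=C)[C@H]12 | intermediate
20 | (6R,7R,8S)-8,14-dihydroxy-15-(4-methoxybenzyloxy)germacra-1(10),4,11(13)-trien-12,6-olide | O[C@H]1C/C(CO)=C\CC/C(COCc3ccc(OC)cc3)=C\[C@H]2OC(=O)C(=C)[C@H]12 | intermediate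
21 | (6R,7R,8S)-14-acetoxy-8-hydroxy-15-(4-methoxybenzyloxy)germacra-1(10),4,11(13)-trien-12,6-olide | O[C@H]1C/C(COC(C)=O)=C\CC/C(COCc3ccc(OC)cc3)=C\[C@H]2OC(=O)C(=C)[C@H]12 | intermediate
22 | ethyl 2-(hydroxymethyl)acrylate | C=C(CO)C(=O)OCC | starting material
23 | ethyl 2-[(tert-butyldimethylsilyloxy)methyl]acrylate | C=C(CO[Si](C)(C)C(C)(C)C)C(=O)OCC | intermediate
24 | 2-[(tert-butyldimethylsilyloxy)methyl]acrylic acid | C=C(CO[Si](C)(C)C(C)(C)C)C(=O)O | intermediate
25 | (6R,7R,8S)-14-acetoxy-8-{2-[(tert-butyldimethylsilyloxy)methyl]acryloyloxy}-15-(4-methoxybenzyloxy)germacra-1(10),4,11(13)-trien-12,6-olide | C=C(CO[Si](C)(C)C(C)(C)C)C(=O)O[C@H]1C/C(COC(C)=O)=C\CC/C(COCc3ccc(OC)cc3)=C\[C@H]2OC(=O)C(=C)[C@H]12 | intermediate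
26 | (6R,7R,8S)-14-acetoxy-8-{2-[(tert-butyldimethylsilyloxy)methyl]acryloyloxy}-15-hydroxygermacra-1(10),4,11(13)-trien-12,6-olide | C=C(CO[Si](C)(C)C(C)(C)C)C(=O)O[C@H]1C/C(COC(C)=O)=C\CC/C(CO)=C\[C@H]2OC(=O)C(=C)[C@H]12 | intermediate
27 | (6R,7R,8S)-14-acetoxy-8-{2-[(tert-butyldimethylsilyloxy)methyl]acryloyloxy}-15-oxogermacra-1(10),4,11(13)-trien-12,6-olide | C=C(CO[Si](C)(C)C(C)(C)C)C(=O)O[C@H]1C/C(COC(C)=O)=C\CC/C(C=O)=C\[C@H]2OC(=O)C(=C)[C@H]12 | intermediate
28 | (6R,7R,8S)-14-acetoxy-8-[2-(hydroxymethyl)acryloyloxy]-15-oxogermacra-1(10),4,11(13)-trien-12,6-olide, 1(10)E,4E (CNP0198933.2) | C=C(CO)C(=O)O[C@H]1C/C(COC(C)=O)=C\CC/C(C=O)=C\[C@H]2OC(=O)C(=C)[C@H]12 | target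

**Step count and risks**

Total step count: 19. Longest linear sequence: 16 steps (steps 1–5, 7–13, 16–19); step 6 and steps 14–15 are side branches.

Most likely to fail, step 11 (key step). The process at risk is low productive turnover: the bromoacrylate can be lost by self-coupling and polymerisation, the new exo-methylene lactone can be vinylated a second time, and the allylpalladium can collapse by β-hydride elimination. The fallback sets out from 15 and separates ring closure from the carbonyl oxidation level. Annulation of 15 with 2-bromoprop-2-en-1-ol (Pd(OAc)2, n-Bu4NCl, NaHCO3, DMF, 80 °C), a partner that is not an acrylate and whose product is not a Heck acceptor, should give the cyclic ether (6R,7S,8S)-8,14-bis(tert-butyldimethylsilyloxy)-15-(4-methoxybenzyloxy)-6,12-epoxygermacra-1(10),4,11(13)-triene F1. Allylic oxidation of the ring O–CH2 group of F1 (CrO3·3,5-dimethylpyrazole, CH2Cl2, −20 °C) then leads to 19, where the route is rejoined.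

Second, step 10. The process at risk is acyclic diene metathesis oligomerisation of the flexible chain, together with formation of the ring-trans C6=C7 isomer. The fallback sets out from 12 and moves ring closure in front of the lactone reduction, so that the substrate is the rigid alkylidene lactone rather than the open bis-silyl ether. Ring-closing metathesis of 12 with the same ruthenium catalyst in dilute toluene at 60 °C should give the bridged (8S)-15-(4-methoxybenzyloxy)germacra-1(10),4,6-trien-14,8-olide F2. Reduction with i-Bu2AlH in CH2Cl2 at −78 °C opens it to (8S)-15-(4-methoxybenzyloxy)germacra-1(10),4,6-triene-8,14-diol F3, and silylation (TBSCl, imidazole, DMF) gives 15, where the route is rejoined.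

Third, step 13. The process at risk is over-acylation to the diacetate and incomplete discrimination between the two hydroxyls. The fallback sets out from 19 and replaces chemoselective acylation by stepwise unmasking. Brief treatment of 19 with HF·pyridine in pyridine/THF at −20 °C removes only the primary allylic silyl ether to give (6R,7S,8S)-8-(tert-butyldimethylsilyloxy)-14-hydroxy-15-(4-methoxybenzyloxy)germacra-1(10),4,11(13)-trien-12,6-olide F4. Acetylation (Ac2O, pyridine, DMAP, CH2Cl2) gives (6R,7S,8S)-14-acetoxy-8-(tert-butyldimethylsilyloxy)-15-(4-methoxybenzyloxy)germacra-1(10),4,11(13)-trien-12,6-olide F5, and HF·pyridine at rt then frees the C8 hydroxyl to give 21, where the route is rejoined.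

**Further compounds**

F1 | step 11 | (6R,7S,8S)-8,14-bis(tert-butyldimethylsilyloxy)-15-(4-methoxybenzyloxy)-6,12-epoxygermacra-1(10),4,11(13)-triene | CC(C)(C)[Si](C)(C)O[C@H]1C/C(CO[Si](C)(C)C(C)(C)C)=C\CC/C(COCc3ccc(OC)cc3)=C\[C@H]2OCC(=C)[C@H]12
F2 | step 10 | (8S)-15-(4-methoxybenzyloxy)germacra-1(10),4,6-trien-14,8-olide | O=C1O[C@H]2C/C1=C\CC/C(COCc3ccc(OC)cc3)=C\C=C/2
F3 | step 10 | (8S)-15-(4-methoxybenzyloxy)germacra-1(10),4,6-triene-8,14-diol | O[C@H]1C/C(CO)=C\CC/C(COCc2ccc(OC)cc2)=C\C=C/1
F4 | step 13 | (6R,7S,8S)-8-(tert-butyldimethylsilyloxy)-14-hydroxy-15-(4-methoxybenzyloxy)germacra-1(10),4,11(13)-trien-12,6-olide | CC(C)(C)[Si](C)(C)O[C@H]1C/C(CO)=C\CC/C(COCc3ccc(OC)cc3)=C\[C@H]2OC(=O)C(=C)[C@H]12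
F5 | step 13 | (6R,7S,8S)-14-acetoxy-8-(tert-butyldimethylsilyloxy)-15-(4-methoxybenzyloxy)germacra-1(10),4,11(13)-trien-12,6-olide | CC(C)(C)[Si](C)(C)O[C@H]1C/C(COC(C)=O)=C\CC/C(COCc3ccc(OC)cc3)=C\[C@H]2OC(=O)C(=C)[C@H]12
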